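Amber and teal carry the same loading of initiator, yet at 4.00 min teal holds 2.0% of its free monomer and amber 56.3%.

the same everywhere: initiator 1 mol%

| run | free monomer | remark | time |
|---|---|---|---|
| amber | 0.44 M | run made earlier |  |
| teal | 1.5 M | run made earlier |  |
| ash | 0.75 M |  | 4.0 min |
| alder | 2.5 M |  | 4.0 min |

| run | time / min | monomer in chains / % | free monomer / % |
|---|---|---|---|
| amber | 0.333 | 2.7 | 95.0 |
| amber | 0.667 | 5.7 | 91.1 |
| amber | 1.50 | 11.3 | 80.9 |
| amber | 4.00 | 26.3 | 56.3 |
| teal | 0.500 | 35.6 | 62.4 |
| teal | 1.33 | 69.0 | 27.1 |
| teal | 2.50 | 86.2 | 8.6 |
| teal | 4.00 | 92.8 | 2.0 |

(each reading ± 0.3 percentage points)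

- the average divides the monomer in chains by the number of chains begun, living and dead together
- the analysis behind the earlier runs scatters by 0.3 percentage points, standard deviation
- the earlier runs do not show the number of chains; that part of a forecast is a guess

* which of the two ends with the longer chains by the average number of monomer units in a chain (chains begun, living or dead) ("neither" if they lie within 10%) (ash / alder / neither)
* average number of monomer units in a chain (chains begun, living or dead) at the end, ash
* average number of monomer units in a chain (chains begun, living or dead) at the end, alder

I read a first-order loss rate from one reading in each run: 0.144 min⁻¹ in amber and 0.981 min⁻¹ in teal. Multiplying each by the share of reacted monomer found in chains gives the chain frequency, a pseudo-first-order rate: 0.0864 min⁻¹ and 0.926 min⁻¹. The remainder is a side loss of 0.0572 min⁻¹, and teal gives 0.0550 min⁻¹. The chain order is 1.93, the steepness of chain frequency against charge at fixed loading. I take growing ends to scale with the charge by that order.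

Now the ladder. I take whatever sets the growing ends to be over before amber's first reading, which already gives a loss rate of 0.154 min⁻¹. Next, alder's chain frequency comes to 2.48 min⁻¹, so with the side loss its free monomer has a lifetime of 0.394 min. Ash follows: its chain frequency comes to 0.242 min⁻¹, which gives a lifetime of 3.34 min. The side loss by itself has a lifetime of 17.5 min, longer than either of these. So at 4.0 min I expect 97.7% in chains for alder and 56.5% for ash. Length is monomer in chains over ends, so ash over alder comes to 1.78. The runs show no number of chains, so I commit to this ratio and to ash.

The forecast differs from my reckoning: alder, with 70 (58 to 125) for ash and 98 (90 to 118) for alder, on the ground “This suggests a poison”.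

The flask gives ash: 1450 for ash and 832 for alder, a ratio of 1.74.

    initiator → spent initiator (k = 0.620 s⁻¹)
    free monomer + living end → monomer in chains + living end, rate k2*[living end]*[free monomer] (k = 14.0 L mol⁻¹ s⁻¹)
    free monomer → uncatalysed product (k = 9.50 × 10⁻⁴ s⁻¹)
    free monomer + initiator → living end + monomer in chains (k = 0.0340 L mol⁻¹ s⁻¹)

The chain order puts alder's living ends at 10.3 times ash's, and at 4.00 min the flasks hold 0.00293 M against 2.95 × 10⁻⁴ M, a factor of 9.95. Alder's chains are shorter than ash's because of the difference in the charge of free monomer: alder with that difference taken away ends at 1450, not 832. For the neighbour, ash stopped at 2.5 min, the same order gives free monomer of 47.3%, and that flask holds 47.0%, with chains averaging 1090.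

Readings and results come from a simulation for substances that don't exist; noise was put on by code.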